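**Assumption:** eudesmane numbering (C1–C15) is used for positions in all rings and ring precursors, α meaning the face opposite to the C10 methyl group; compounds 1, 3 and 13 are taken as commercially available.

## Retrosynthetic overview

1. Target 23 ⇐ 22 ⇐ 21: final desilylation, and Luche reduction of the 3-oxo-4(15)-ene to set C3.
2. 21 ⇐ 20: ring A is made last by a gold-catalysed 1,2-alkyl shift that expands a 3-ethynylcyclopentan-3-ol into the 3-oxo-4-methylenecyclohexane (C4–C5 bond).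
3. 20 ⇐ 12: C6 esterification with acid 15, reduction of the C1 ketone, and oxidation of the isopropenyl group to the methyl acrylate.
4. 12 ⇐ 11: ring B by carbonyl-ene cyclisation (C6–C7 bond, C6 and C7 stereocentres) on a trans-1,2-disubstituted cyclopentane.
5. 11 ⇐ 8 ⇐ 1: two successive anti-selective conjugate additions to (S)-4-silyloxycyclopentenone (homoprenyl, then methyl with orthoformate trapping) set C10 and C5. Ring order: cyclopentane from 1 → ring B → ring A.

## Route

Step 1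
Reactants: 1 (S)-4-hydroxycyclopent-2-en-1-one
Product: 2 (S)-4-(triethylsilyloxy)cyclopent-2-en-1-one
Conditions: TESCl, imidazole, CH2Cl2, 0 °C
Reagents that add atoms: chlorotriethylsilane, CC[Si](Cl)(CC)CC
Why: Imidazole-mediated O-silylation (silyl ether protection) leaves the stereocentre untouched; the α-silyloxy group at C1 is the control element for the next two C–C bond formations.

Step 2
Reactants: 2 (S)-4-(triethylsilyloxy)cyclopent-2-en-1-one; 3 5-bromo-2-methylpent-2-ene
Product: 6 (S)-3-(4-methylpent-3-en-1-yl)-4-(triethylsilyloxy)cyclopent-2-en-1-one, via homoprenylmagnesium bromide 4 (not isolated), via homoprenyl TMS enol ether 5 (not isolated)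
Conditions: 3, Mg, THF, rt; then 2, CuBr·SMe2 (10 mol %), TMSCl, HMPA, THF, −78 °C; crude 5, Pd(OAc)2 (10 mol %), O2 (1 atm), DMSO, 40 °C
Reagents that add atoms: none
Why: Copper-catalysed, TMSCl-accelerated conjugate addition of the Grignard reagent followed by Saegusa–Ito dehydrosilylation (divalent palladium, reoxidised by O2) re-forms the enone with the C9–C13 chain on C10; the transient C10 stereocentre is erased, so only the C1 silyloxy centre remains.

Step 3
Reactants: 6 (S)-3-(4-methylpent-3-en-1-yl)-4-(triethylsilyloxy)cyclopent-2-en-1-one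
Product: 8 (2S,3R,4S)-2-(dimethoxymethyl)-3-methyl-3-(4-methylpent-3-en-1-yl)-4-(triethylsilyloxy)cyclopentan-1-one, via quaternary TMS enol ether 7 (not isolated)
Conditions: MeMgBr, CuBr·SMe2 (10 mol %), TMSCl, HMPA, THF, −78 → −40 °C; crude 7, HC(OMe)3, TMSOTf (10 mol %), CH2Cl2, −78 °C
Reagents that add atoms: methylmagnesium bromide, C[Mg]Br; trimethyl orthoformate, COC(OC)OC
Why: Copper-catalysed conjugate addition puts methyl on C10 anti to the C1 silyloxy group (methyl β, chain α), and the Mukaiyama-type orthoformate condensation (Noyori conditions) attacks C5 of the silyl enol ether from the β face, anti to both the silyloxy group and the chain, giving the trans C5/C10 relationship needed for the trans ring fusion.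

Step 4
Reactants: 8 (2S,3R,4S)-2-(dimethoxymethyl)-3-methyl-3-(4-methylpent-3-en-1-yl)-4-(triethylsilyloxy)cyclopentan-1-one
Product: 9 (1S,2R,3R,4S)-2-(dimethoxymethyl)-1-ethynyl-3-methyl-3-(4-methylpent-3-en-1-yl)-4-(triethylsilyloxy)cyclopentan-1-ol
Conditions: HC≡CMgBr, CeCl3, THF, −78 → 0 °C
Reagents that add atoms: ethynylmagnesium bromide, C#C[Mg]Br
Why: Cerium-mediated 1,2-addition (Imamoto conditions) of the acetylide to the hindered, enolisable ketone brings in C4 and C15; attack anti to the neighbouring dimethoxymethyl group should give mainly the epimer shown, and the C3 centre becomes sp2 again in step 15, so its configuration is inconsequential.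

Step 5
Reactants: 9 (1S,2R,3R,4S)-2-(dimethoxymethyl)-1-ethynyl-3-methyl-3-(4-methylpent-3-en-1-yl)-4-(triethylsilyloxy)cyclopentan-1-ol
Product: 10 (1R,2R,3S,5S)-5-ethynyl-3,5-dihydroxy-2-methyl-2-(4-methylpent-3-en-1-yl)cyclopentane-1-carbaldehyde
Conditions: TsOH·H2O (10 mol %), acetone/H2O 10:1, rt
Reagents that add atoms: water, O
Why: Mild acid-catalysed acetal hydrolysis and TES ether cleavage in one operation unmask the C6 aldehyde and the C1 alcohol without touching a stereocentre; the C1-OH is trans to the formyl group, so no lactol forms.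

Step 6
Reactants: 10 (1R,2R,3S,5S)-5-ethynyl-3,5-dihydroxy-2-methyl-2-(4-methylpent-3-en-1-yl)cyclopentane-1-carbaldehyde
Product: 11 (1R,2R,5S)-5-ethynyl-5-hydroxy-2-methyl-2-(4-methylpent-3-en-1-yl)-3-oxocyclopentane-1-carbaldehyde
Conditions: Dess–Martin periodinane, pyridine, CH2Cl2, 0 °C → rt
Reagents that add atoms: none
Why: Dess–Martin oxidation affects only the secondary C1 alcohol (tertiary propargylic alcohol and aldehyde are inert); the C1 control centre has done its work and is removed so that C1 can be reset by reduction once the bicycle exists.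

Step 7
Reactants: 11 (1R,2R,5S)-5-ethynyl-5-hydroxy-2-methyl-2-(4-methylpent-3-en-1-yl)-3-oxocyclopentane-1-carbaldehyde
Product: 12 (3S,3aS,4S,5S,7aR)-3-ethynyl-3,4-dihydroxy-7a-methyl-5-(prop-1-en-2-yl)octahydro-1H-inden-1-one
Conditions: ZnBr2 (2 equiv), CH2Cl2, 0 °C
Reagents that add atoms: none
Why: Intramolecular carbonyl-ene cyclisation (citronellal-to-isopulegol type) closes ring B through a chair transition state with the carbonyl oxygen and the developing isopropenyl group both equatorial, giving 6α-OH and 7β-isopropenyl on a trans-fused hydrindane.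

Step 8
Reactants: 13 methyl 2-(hydroxymethyl)prop-2-enoate
Product: 14 methyl 2-{[(tert-butyldimethylsilyl)oxy]methyl}prop-2-enoate
Conditions: TBSCl, imidazole, CH2Cl2, 0 °C → rt
Reagents that add atoms: tert-butylchlorodimethylsilane, CC(C)(C)[Si](C)(C)Cl
Why: Standard silyl ether protection of the primary allylic alcohol.

Step 9
Reactants: 14 methyl 2-{[(tert-butyldimethylsilyl)oxy]methyl}prop-2-enoate
Product: 15 2-{[(tert-butyldimethylsilyl)oxy]methyl}prop-2-enoic acid
Conditions: LiOH, THF/H2O 3:1, 0 °C → rt; then 1 M HCl to pH 4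
Reagents that add atoms: lithium hydroxide, [Li+].[OH-]
Why: Ester saponification; the primary TBS ether survives aqueous LiOH at room temperature.

Step 10
Reactants: 12 (3S,3aS,4S,5S,7aR)-3-ethynyl-3,4-dihydroxy-7a-methyl-5-(prop-1-en-2-yl)octahydro-1H-inden-1-one; 15 2-{[(tert-butyldimethylsilyl)oxy]methyl}prop-2-enoic acid
Product: 16 (3S,3aS,4S,5S,7aR)-3-ethynyl-3-hydroxy-7a-methyl-1-oxo-5-(prop-1-en-2-yl)octahydro-1H-inden-4-yl 2-{[(tert-butyldimethylsilyl)oxy]methyl}prop-2-enoate
Conditions: 15 (3 equiv), DIC, DMAP, CH2Cl2, 0 °C → rt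
Reagents that add atoms: none
Why: Steglich esterification acylates the only secondary alcohol (C6-OH); the tertiary propargylic C3-OH is too hindered to compete, and no stereocentre is affected.

Step 11
Reactants: 16 (3S,3aS,4S,5S,7aR)-3-ethynyl-3-hydroxy-7a-methyl-1-oxo-5-(prop-1-en-2-yl)octahydro-1H-inden-4-yl 2-{[(tert-butyldimethylsilyl)oxy]methyl}prop-2-enoate
Product: 17 (1R,3S,3aS,4S,5S,7aR)-3-ethynyl-1,3-dihydroxy-7a-methyl-5-(prop-1-en-2-yl)octahydro-1H-inden-4-yl 2-{[(tert-butyldimethylsilyl)oxy]methyl}prop-2-enoate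
Conditions: NaBH4, CeCl3·7H2O, MeOH, −78 °C
Reagents that add atoms: none
Why: Luche reduction; hydride attacks the cyclopentanone from the α face, opposite the angular methyl group (as in 17-keto steroids), giving the 1β-alcohol, and the acrylate ester is not reduced at −78 °C.

Step 12
Reactants: 17 (1R,3S,3aS,4S,5S,7aR)-3-ethynyl-1,3-dihydroxy-7a-methyl-5-(prop-1-en-2-yl)octahydro-1H-inden-4-yl 2-{[(tert-butyldimethylsilyl)oxy]methyl}prop-2-enoate
Product: 18 (1R,3S,3aS,4S,5S,7aR)-3-ethynyl-1,3-dihydroxy-7a-methyl-5-(3-oxoprop-1-en-2-yl)octahydro-1H-inden-4-yl 2-{[(tert-butyldimethylsilyl)oxy]methyl}prop-2-enoate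
Conditions: SeO2, 1,4-dioxane, 70 °C
Reagents that add atoms: selenium dioxide, O=[Se]=O
Why: Riley allylic oxidation (ene reaction then [2,3]-shift) converts the isopropenyl methyl group into the 2-substituted acrolein; the electron-poor acrylate and the alkyne, which has no propargylic hydrogen, are inert.

Step 13
Reactants: 18 (1R,3S,3aS,4S,5S,7aR)-3-ethynyl-1,3-dihydroxy-7a-methyl-5-(3-oxoprop-1-en-2-yl)octahydro-1H-inden-4-yl 2-{[(tert-butyldimethylsilyl)oxy]methyl}prop-2-enoate
Product: 19 2-[(1R,3S,3aS,4S,5S,7aR)-4-({2-[(tert-butyldimethylsilyloxy)methyl]prop-2-enoyl}oxy)-3-ethynyl-1,3-dihydroxy-7a-methyloctahydro-1H-inden-5-yl]prop-2-enoic acid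
Conditions: NaClO2, NaH2PO4, 2-methylbut-2-ene, t-BuOH/H2O, 0 °C → rt
Reagents that add atoms: sodium chlorite, [Na+].[O-]Cl=O
Why: Pinnick oxidation takes the enal to the acrylic acid without touching the alcohols, alkyne or silyl ether, the alkene scavenger removing HOCl.

Step 14
Reactants: 19 2-[(1R,3S,3aS,4S,5S,7aR)-4-({2-[(tert-butyldimethylsilyloxy)methyl]prop-2-enoyl}oxy)-3-ethynyl-1,3-dihydroxy-7a-methyloctahydro-1H-inden-5-yl]prop-2-enoic acid
Product: 20 methyl 2-[(1R,3S,3aS,4S,5S,7aR)-4-({2-[(tert-butyldimethylsilyloxy)methyl]prop-2-enoyl}oxy)-3-ethynyl-1,3-dihydroxy-7a-methyloctahydro-1H-inden-5-yl]prop-2-enoate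
Conditions: MeI, KHCO3, DMF, rt
Reagents that add atoms: iodomethane, CI
Why: SN2 O-alkylation of the carboxylate under weakly basic conditions gives the methyl ester; alcohols and the terminal alkyne are not deprotonated by KHCO3.

Step 15
Reactants: 20 methyl 2-[(1R,3S,3aS,4S,5S,7aR)-4-({2-[(tert-butyldimethylsilyloxy)methyl]prop-2-enoyl}oxy)-3-ethynyl-1,3-dihydroxy-7a-methyloctahydro-1H-inden-5-yl]prop-2-enoate
Product: 21 methyl 2-[(1S,2S,4aR,5R,8aR)-1-({2-[(tert-butyldimethylsilyloxy)methyl]prop-2-enoyl}oxy)-5-hydroxy-4a-methyl-8-methylidene-7-oxodecahydronaphthalen-2-yl]prop-2-enoate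
Conditions: [(2,4-(t-Bu)2C6H3O)3P]AuNTf2 (5 mol %), CH2Cl2, rt
Reagents that add atoms: none
Why: Proposed new method: a cationic monovalent gold phosphite complex activates the terminal alkyne of the tertiary propargylic alcohol, the C3–C5 σ-bond migrates to the internal alkyne carbon while the carbinol becomes the C3 ketone (semipinacol-type 1,2-alkyl shift), and protodeauration of the vinyl-gold species gives the exocyclic methylene; the more substituted C5 should migrate in preference to the C2 methylene (deactivated by the β-hydroxyl at C1) and with retention, so the trans-hydrindane becomes the trans-decalin with 5α-H; the closest known reaction type is the gold-catalysed ring expansion of 1-alkynylcyclobutanols and 1-alkynylcyclopropanols to 2-alkylidenecycloalkanones, shown only for strained rings, whereas here the driving force is the alkyne-to-enone conversion plus relief of trans-hydrindane strain.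

Step 16
Reactants: 21 methyl 2-[(1S,2S,4aR,5R,8aR)-1-({2-[(tert-butyldimethylsilyloxy)methyl]prop-2-enoyl}oxy)-5-hydroxy-4a-methyl-8-methylidene-7-oxodecahydronaphthalen-2-yl]prop-2-enoate
Product: 22 methyl 2-[(1S,2S,4aR,5R,7S,8aS)-1-({2-[(tert-butyldimethylsilyloxy)methyl]prop-2-enoyl}oxy)-5,7-dihydroxy-4a-methyl-8-methylidenedecahydronaphthalen-2-yl]prop-2-enoate
Conditions: NaBH4, CeCl3·7H2O, MeOH, −78 °C
Reagents that add atoms: none
Why: Luche 1,2-reduction of the exocyclic enone; axial hydride delivery from the α face of the trans-decalin gives the equatorial 3β-allylic alcohol (as for 3-keto-5α-steroids) without conjugate reduction of either acrylate.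

Step 17
Reactants: 22 methyl 2-[(1S,2S,4aR,5R,7S,8aS)-1-({2-[(tert-butyldimethylsilyloxy)methyl]prop-2-enoyl}oxy)-5,7-dihydroxy-4a-methyl-8-methylidenedecahydronaphthalen-2-yl]prop-2-enoate
Product: 23 methyl 2-[(1S,2S,4aR,5R,7S,8aS)-5,7-dihydroxy-1-{[2-(hydroxymethyl)prop-2-enoyl]oxy}-4a-methyl-8-methylidenedecahydronaphthalen-2-yl]prop-2-enoate
Conditions: HF·pyridine, pyridine, THF, 0 °C → rt
Reagents that add atoms: none
Why: Buffered fluoride desilylation of the primary TBS ether is non-basic, so acyl migration and Michael addition to the acrylates are avoided; no stereocentre is touched.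

## Compound list

1 | (S)-4-hydroxycyclopent-2-en-1-one | O=C1C=C[C@@H](O)C1 | starting material
2 | (S)-4-(triethylsilyloxy)cyclopent-2-en-1-one | O=C1C=C[C@@H](O[Si](CC)(CC)CC)C1 | intermediate
3 | 5-bromo-2-methylpent-2-ene | CC(C)=CCCBr | starting material
4 | (4-methylpent-3-en-1-yl)magnesium bromide | CC(C)=CCC[Mg]Br | intermediate
5 | (3S,4S)-3-(4-methylpent-3-en-1-yl)-4-(triethylsilyloxy)-1-(trimethylsilyloxy)cyclopent-1-ene | C[Si](C)(C)OC1=C[C@H](CCC=C(C)C)[C@@H](O[Si](CC)(CC)CC)C1 | intermediate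
6 | (S)-3-(4-methylpent-3-en-1-yl)-4-(triethylsilyloxy)cyclopent-2-en-1-one | O=C1C=C(CCC=C(C)C)[C@@H](O[Si](CC)(CC)CC)C1 | intermediate
7 | (3R,4S)-3-methyl-3-(4-methylpent-3-en-1-yl)-4-(triethylsilyloxy)-1-(trimethylsilyloxy)cyclopent-1-ene | C[Si](C)(C)OC1=C[C@@](C)(CCC=C(C)C)[C@@H](O[Si](CC)(CC)CC)C1 | intermediate
8 | (2S,3R,4S)-2-(dimethoxymethyl)-3-methyl-3-(4-methylpent-3-en-1-yl)-4-(triethylsilyloxy)cyclopentan-1-one | O=C1[C@H](C(OC)OC)[C@@](C)(CCC=C(C)C)[C@@H](O[Si](CC)(CC)CC)C1 | intermediate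
9 | (1S,2R,3R,4S)-2-(dimethoxymethyl)-1-ethynyl-3-methyl-3-(4-methylpent-3-en-1-yl)-4-(triethylsilyloxy)cyclopentan-1-ol | C#C[C@@]1(O)[C@H](C(OC)OC)[C@@](C)(CCC=C(C)C)[C@@H](O[Si](CC)(CC)CC)C1 | intermediate
10 | (1R,2R,3S,5S)-5-ethynyl-3,5-dihydroxy-2-methyl-2-(4-methylpent-3-en-1-yl)cyclopentane-1-carbaldehyde | C#C[C@@]1(O)[C@H](C=O)[C@@](C)(CCC=C(C)C)[C@@H](O)C1 | intermediate
11 | (1R,2R,5S)-5-ethynyl-5-hydroxy-2-methyl-2-(4-methylpent-3-en-1-yl)-3-oxocyclopentane-1-carbaldehyde | C#C[C@@]1(O)[C@H](C=O)[C@@](C)(CCC=C(C)C)C(=O)C1 | intermediate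
12 | (3S,3aS,4S,5S,7aR)-3-ethynyl-3,4-dihydroxy-7a-methyl-5-(prop-1-en-2-yl)octahydro-1H-inden-1-one | O[C@@H]1[C@H]2[C@](O)(C#C)CC(=O)[C@]2(C)CC[C@H]1C(C)=C | intermediate
13 | methyl 2-(hydroxymethyl)prop-2-enoate | C=C(CO)C(=O)OC | starting material
14 | methyl 2-{[(tert-butyldimethylsilyl)oxy]methyl}prop-2-enoate | C=C(CO[Si](C)(C)C(C)(C)C)C(=O)OC | intermediate
15 | 2-{[(tert-butyldimethylsilyl)oxy]methyl}prop-2-enoic acid | C=C(CO[Si](C)(C)C(C)(C)C)C(=O)O | intermediate
16 | (3S,3aS,4S,5S,7aR)-3-ethynyl-3-hydroxy-7a-methyl-1-oxo-5-(prop-1-en-2-yl)octahydro-1H-inden-4-yl 2-{[(tert-butyldimethylsilyl)oxy]methyl}prop-2-enoate | C=C(CO[Si](C)(C)C(C)(C)C)C(=O)O[C@@H]1[C@H]2[C@](O)(C#C)CC(=O)[C@]2(C)CC[C@H]1C(C)=C | intermediate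
17 | (1R,3S,3aS,4S,5S,7aR)-3-ethynyl-1,3-dihydroxy-7a-methyl-5-(prop-1-en-2-yl)octahydro-1H-inden-4-yl 2-{[(tert-butyldimethylsilyl)oxy]methyl}prop-2-enoate | C=C(CO[Si](C)(C)C(C)(C)C)C(=O)O[C@@H]1[C@H]2[C@](O)(C#C)C[C@@H](O)[C@]2(C)CC[C@H]1C(C)=C | intermediate
18 | (1R,3S,3aS,4S,5S,7aR)-3-ethynyl-1,3-dihydroxy-7a-methyl-5-(3-oxoprop-1-en-2-yl)octahydro-1H-inden-4-yl 2-{[(tert-butyldimethylsilyl)oxy]methyl}prop-2-enoate | C=C(CO[Si](C)(C)C(C)(C)C)C(=O)O[C@@H]1[C@H]2[C@](O)(C#C)C[C@@H](O)[C@]2(C)CC[C@H]1C(=C)C=O | intermediate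
19 | 2-[(1R,3S,3aS,4S,5S,7aR)-4-({2-[(tert-butyldimethylsilyloxy)methyl]prop-2-enoyl}oxy)-3-ethynyl-1,3-dihydroxy-7a-methyloctahydro-1H-inden-5-yl]prop-2-enoic acid | C=C(CO[Si](C)(C)C(C)(C)C)C(=O)O[C@@H]1[C@H]2[C@](O)(C#C)C[C@@H](O)[C@]2(C)CC[C@H]1C(=C)C(=O)O | intermediate
20 | methyl 2-[(1R,3S,3aS,4S,5S,7aR)-4-({2-[(tert-butyldimethylsilyloxy)methyl]prop-2-enoyl}oxy)-3-ethynyl-1,3-dihydroxy-7a-methyloctahydro-1H-inden-5-yl]prop-2-enoate | C=C(CO[Si](C)(C)C(C)(C)C)C(=O)O[C@@H]1[C@H]2[C@](O)(C#C)C[C@@H](O)[C@]2(C)CC[C@H]1C(=C)C(=O)OC | intermediate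
21 | methyl 2-[(1S,2S,4aR,5R,8aR)-1-({2-[(tert-butyldimethylsilyloxy)methyl]prop-2-enoyl}oxy)-5-hydroxy-4a-methyl-8-methylidene-7-oxodecahydronaphthalen-2-yl]prop-2-enoate | C=C(CO[Si](C)(C)C(C)(C)C)C(=O)O[C@@H]1[C@H]2C(=C)C(=O)C[C@@H](O)[C@]2(C)CC[C@H]1C(=C)C(=O)OC | intermediate
22 | methyl 2-[(1S,2S,4aR,5R,7S,8aS)-1-({2-[(tert-butyldimethylsilyloxy)methyl]prop-2-enoyl}oxy)-5,7-dihydroxy-4a-methyl-8-methylidenedecahydronaphthalen-2-yl]prop-2-enoate | C=C(CO[Si](C)(C)C(C)(C)C)C(=O)O[C@@H]1[C@H]2C(=C)[C@@H](O)C[C@@H](O)[C@]2(C)CC[C@H]1C(=C)C(=O)OC | intermediate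
23 | methyl 2-[(1S,2S,4aR,5R,7S,8aS)-5,7-dihydroxy-1-{[2-(hydroxymethyl)prop-2-enoyl]oxy}-4a-methyl-8-methylidenedecahydronaphthalen-2-yl]prop-2-enoate | C=C(CO)C(=O)O[C@@H]1[C@H]2C(=C)[C@@H](O)C[C@@H](O)[C@]2(C)CC[C@H]1C(=C)C(=O)OC | target

## Step count and risks

Total step count: 17. Longest linear sequence: 15 (steps 1–7 and 10–17, from 1); steps 8–9 make the acid 15.

**Step 15 (the new gold-catalysed ring expansion).** Without small-ring strain the 1,2-shift may be slower than Meyer–Schuster rearrangement or hydration of the propargylic alcohol, and C2 could migrate instead of C5. The fallback sets out from 20 and returns at 21 using known reactions. Semihydrogenation of the alkyne (H2, Pd/CaCO3 poisoned with Pb(OAc)2, quinoline, EtOAc) gives the vinyl carbinol F1. Hydroxyl-directed epoxidation (VO(acac)2, t-BuOOH, CH2Cl2) gives the epoxy alcohol F2. BF3·OEt2 at −78 °C then triggers the semipinacol rearrangement of this 2,3-epoxy alcohol, C5 migrating to C4 with ring expansion, to give the β-hydroxymethyl ketone F3. MsCl/Et3N at −20 °C sulfonylates the primary alcohol selectively to the primary mesylate F4, and DBU eliminates it to the exocyclic enone 21.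

**Step 3 (quaternary centre plus orthoformate trapping).** The conjugate addition next to the silyloxy-bearing carbon is hindered, the C5 facial selectivity rests on steric arguments, and the acetal could undergo a Prins reaction with the trisubstituted alkene under the Lewis acid. The fallback sets out from 6 and returns at 11. The conjugate addition is run as before to the silyl enol ether 7, the lithium enolate is regenerated with MeLi and trapped with monomeric formaldehyde (aldol) to give the hydroxymethyl ketone F5. Silylation (TBSCl, imidazole) gives the bis-silyl ether F6, and HC≡CMgBr/CeCl3 gives the ethynyl carbinol F7. HF·pyridine removes both silyl groups to give the triol F8, and Dess–Martin periodinane (2.5 equiv) oxidises the primary alcohol to the aldehyde and the secondary alcohol to the ketone, giving 11.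

**Step 7 (carbonyl-ene cyclisation).** The aldehyde is flanked by two quaternary carbons and the tertiary propargylic carbinol is an acid-sensitive aldol-type centre, so the Lewis acid may cause dehydration or a poor diastereomer ratio. The fallback sets out from 11 and returns at 12. Selenium-catalysed allylic chlorination of the trisubstituted alkene (N-chlorosuccinimide, PhSeCl 10 mol %, CH2Cl2) gives the transposed allylic chloride F9. Intramolecular Nozaki–Hiyama allylation with divalent chromium (CrCl2, LiI, THF/DMF) then adds the allylchromium through its substituted terminus to the aldehyde with anti selectivity, giving the same 6α-hydroxy-7β-isopropenyl hydrindanone 12.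

## Further compounds

F1 | step 15 | vinyl carbinol: compound 20 with the C3 ethynyl group reduced to ethenyl, all stereocentres as in 20 | C=C(CO[Si](C)(C)C(C)(C)C)C(=O)O[C@@H]1[C@H]2[C@](O)(C=C)C[C@@H](O)[C@]2(C)CC[C@H]1C(=C)C(=O)OC
F2 | step 15 | epoxy alcohol: F1 with the vinyl group epoxidised to an oxiranyl group (epimers at the new oxirane carbon) | C=C(CO[Si](C)(C)C(C)(C)C)C(=O)O[C@@H]1[C@H]2[C@](O)(C3CO3)C[C@@H](O)[C@]2(C)CC[C@H]1C(=C)C(=O)OC
F3 | step 15 | β-hydroxymethyl ketone: ring-expanded decalin, 3-oxo-4-(hydroxymethyl) in place of the 3-oxo-4-methylidene unit of 21 (epimers at C4) | C=C(CO[Si](C)(C)C(C)(C)C)C(=O)O[C@@H]1[C@H]2C(CO)C(=O)C[C@@H](O)[C@]2(C)CC[C@H]1C(=C)C(=O)OC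
F4 | step 15 | primary mesylate of F3 | C=C(CO[Si](C)(C)C(C)(C)C)C(=O)O[C@@H]1[C@H]2C(COS(C)(=O)=O)C(=O)C[C@@H](O)[C@]2(C)CC[C@H]1C(=C)C(=O)OC
F5 | step 3 | (2S,3R,4S)-2-(hydroxymethyl)-3-methyl-3-(4-methylpent-3-en-1-yl)-4-(triethylsilyloxy)cyclopentan-1-one | O=C1[C@H](CO)[C@@](C)(CCC=C(C)C)[C@@H](O[Si](CC)(CC)CC)C1
F6 | step 3 | tert-butyldimethylsilyl ether of F5 at the primary alcohol | O=C1[C@H](CO[Si](C)(C)C(C)(C)C)[C@@](C)(CCC=C(C)C)[C@@H](O[Si](CC)(CC)CC)C1
F7 | step 3 | ethynyl carbinol from F6 (ethynyl trans to the silyloxymethyl group) | C#C[C@@]1(O)[C@H](CO[Si](C)(C)C(C)(C)C)[C@@](C)(CCC=C(C)C)[C@@H](O[Si](CC)(CC)CC)C1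
F8 | step 3 | (1S,2S,3R,4S)-1-ethynyl-2-(hydroxymethyl)-3-methyl-3-(4-methylpent-3-en-1-yl)cyclopentane-1,4-diol | C#C[C@@]1(O)[C@H](CO)[C@@](C)(CCC=C(C)C)[C@@H](O)C1
F9 | step 7 | allylic chloride: compound 11 with the side chain changed to 3-chloro-4-methylpent-4-en-1-yl (epimers at the chlorinated carbon) | C#C[C@@]1(O)[C@H](C=O)[C@@](C)(CCC(Cl)C(C)=C)C(=O)C1
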